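## The problem

CNP0248258.1 is two 2-(2-phenylethyl)chromone units joined by an alkyl aryl ether: O6' of an aromatic 7'-hydroxychromone is bonded to C5 of a 5,6,7,8-tetrahydrochromone. The saturated carbocycle (ring B: C4a, C5, C6, C7, C8, C8a) is fused to the γ-pyranone (ring A) across C4a=C8a. It carries four contiguous oxygenated stereocentres, 5S,6S,7R,8S, with O5 and O8 syn to each other and anti to the cis pair O6/O7. A cis-6,7-diol can be locked in a dioxolane that blocks one face of ring B, so C6/C7 can control C5 and C8 together; no comparable handle works in the other direction, so the absolute configuration has to enter with C6/C7. O5 and O8 are chemically alike but only O5 is arylated, so they must be told apart, and the ether has to be made at a hindered secondary centre. The fragile points are: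

- the C5–O bond, which is allylic to the ring-A enol ether O1–C8a=C4a and ionises in strong acid;
- every ring-B ketone, whose β-oxygens at C5 and C7 leave by E1cB and start aromatisation;
- the base-sensitive pyranones and the free phenol.

The enabling feature is that C5 and C8 are 1,4-related across C4a–C8a, and C8a is at the ketone oxidation level. C5=C4a–C8a(OSi)=C8 is therefore the silyl dienol ether of a known 4,5-dioxygenated cyclohexenone. O2 added across its termini, opposite a 6,7-acetonide, gives the trans,cis,trans oxygen pattern and leaves an enol silane at C8a.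

## Retrosynthesis

Ring-B carbons of all intermediates are called by the chromone locants of the target (C4a, C5–C8, C8a); primed locants belong to the aryl chromone.

**Protecting groups (26 ⇒ 25 ⇒ 24).** The O8–Si bond, the 6,7-ketal and the phenol acetal are cut last. Each group is the one an earlier step needs: the silyl group reaches O8 by itself, the acetonide steers the cycloaddition, and a methoxymethyl ether is small next to the coupling site and inert to base. Fluoride comes first and dilute aqueous acid last, so the ionisable C5–O bond meets acid once, under the mildest conditions. A benzyl ether was rejected because its hydrogenolysis would run beside the allylic C5–O bond.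

**Aryl ether (24 ⇒ 17 + 23).** The C6'–O bond is cut, not the C5–O bond. The C5–O bond and its configuration then come unchanged from the oxygenation step. Cutting C5–O would mean a stereocontrolled substitution at an ionisable allylic centre. The cut gives two chromones of similar size, alcohol 17 and bromide 23. The forward step is a C(sp2)–O coupling of a hindered secondary alcohol with an electron-rich aryl bromide, for which nickel/photoredox catalysis is chosen.

**Aryl chromone (23 ⇒ 22 ⇒ 19 + 20 ⇒ 18).** C2'–C3' and O1'–C2' are cut by the classical Claisen condensation/cyclodehydration. Bromine and both phenol oxygens are already in place in acetophenone 18, and ester 20 supplies the phenylethyl chain. The forward steps ask only for selective protection of the non-chelated phenol.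

**Ring A (17 ⇒ 11 + 14).** C4–C4a and O1–C8a are cut. Acylketene 15, released from dioxinone 14, adds across the C8a=C4a enol silane of 11 and loses silanol. Building ring A late keeps the pyranone out of all ring-B oxygenation chemistry. It requires an enol silane of defined regiochemistry at C8a=C4a. Dioxinone 14 comes from 12 and 13 by γ-alkylation.

**Enol silane and O5 cap (11 ⇒ 10).** Two O–Si bonds are cut. Ketone 10 carries a silyl ether on O8 and a free 5-OH, so one silylating reagent can cap O5 and enolise toward the only unsubstituted α-carbon, C4a.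

**O–O cleavage and silyl shift (10 ⇒ 9 ⇒ 8).** No skeletal bond is cut. Reducing the peroxide of 8 gives cis-diol 9, whose enol silane can hand its silicon only to the neighbouring O8. This separates O8 from O5 without a selective protection and unveils the C8a ketone. The forward step must stay cold and nearly neutral, because the C5 oxygen is β to that ketone.

**Key disconnection (8 ⇒ 7).** C5–O and C8–O are cut together. Stepwise oxygenation (α'-hydroxylation, then enone epoxidation) needs two separate facial selections; the cycloaddition needs one and fixes the syn relation of O5 and O8 by its mechanism. The precursor 7 has two stereocentres in place of four.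

**Diene to feedstock (7 ⇒ 6 ⇒ 5 ⇒ 4 ⇒ 3 ⇒ 2 ⇒ 1).** Diene 7 is the silyl dienol ether of enone 6, which must be (4R,5S). Quinic acid, the usual chiral-pool source of this enone, gives the (4S,5R) antipode by its short route. The enone is therefore taken from meso epoxide 4 by enantioselective rearrangement, where the choice of base antipode selects either series. Epoxide 4 comes from cyclohexa-1,4-diene 1 by dihydroxylation, ketalisation and epoxidation.

## Roads not taken

**Alternative 1:** The cut is the C4a–C5 bond of ring B. The manno-configured aryl 6-deoxyhex-5-enopyranoside A1, whose aglycone is already the benzyl-protected aryl chromone, would be opened at the ring oxygen by TiCl3(OiPr). The enolate carbon (future C4a) would then close on the anomeric carbon (future C5) to give cyclohexanone A2.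

- Merits: all four stereocentres come from the hexose, and the aryl ether is made by glycosylating a phenol. On the aryl ether this road is better than the chosen plan, which needs a late coupling at a hindered alcohol. O5 is also distinct from O8 from the start.
- Weak points: the ring-oxygen cleavage that keeps the aglycone competes with loss of the aryloxide, a good leaving group and a poor donor for the open oxocarbenium ion. The Lewis acid also binds the chromone carbonyl. A2 is a β-aryloxy ketone, so each later enolisation and the hot ring-A annulation invite E1cB loss of the whole aryl chromone. Four benzyl ethers must finally be hydrogenolysed beside the allylic C5–O bond.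
- Comparison: the chosen plan carries the arylation risk instead, but never has a β-aryloxy ketone and adds the aryl group after ring A is in place.

**Alternative 2:** The cut is C4a=C8a. The second-generation Grubbs catalyst would join the vinyl and 1-methoxyvinyl ends of the galacto-derived diene A3 to give the methyl enol ether A4.

- Merits: the stereotetrad is taken from the sugar without any facial-selectivity question. O5 and O8 carry different groups from the outset, which is better than relying on a silyl shift. The enol ether could feed the same acylketene annulation.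
- Weak points: a long protecting-group sequence on an acyclic sugar, two olefinations including an ester methylenation, and a slow metathesis onto a 1,1-disubstituted enol ether that can stall as an alkoxycarbene. The C–O arylation is still needed afterwards.
- Comparison: the chosen plan reaches an equivalent ring B in fewer steps and sets C5 and C8 in one operation, at the price of having to differentiate O5 from O8.

**Alternative 3:** The cut is C4–C4a and O1–C8a, with this step as the centre of the strategy. Thermolysis of dioxinone 14 releases acylketene 15, which adds across enol silane A5 and loses Me3SiOH to give the protected tetrahydrochromone A6.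

- Merits: convergent, neutral, and the bond set is the one the chosen route uses for ring A; for ring A the two are equal.
- Weak points: as a headline it solves only ring A. A5 must already hold four stereocentres and three different protecting groups, and no short source of it is defined. The arylation remains.
- Comparison: the chosen plan takes this annulation over as a supporting step and supplies the stereocontrolled access to ring B that it lacks.

Key step: step 7

## Route

Assumption: the lithium amide of the (S)-diamine is taken to remove the same enantiotopic proton from epoxide 4 as it does from cyclohexene oxide (which gives the (S)-allylic alcohol); if the sense proves opposite, the (R)-diamine is used.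

Step 1
Reactants: 1 cyclohexa-1,4-diene
Product: 2 cis-cyclohex-4-ene-1,2-diol (meso)
Conditions: OsO4 (cat.), NMO, acetone/H2O, 0 °C → rt, diene in excess
Reagents that add atoms: N-methylmorpholine N-oxide, C[N+]1([O-])CCOCC1; water, O
Why: Upjohn dihydroxylation; syn addition gives the cis (meso) diol, and excess diene keeps the second alkene untouched.

Step 2
Reactants: 2 cis-cyclohex-4-ene-1,2-diol
Product: 3 (3aR,7aS)-2,2-dimethyl-3a,4,7,7a-tetrahydro-1,3-benzodioxole (meso acetonide)
Conditions: 2,2-dimethoxypropane, TsOH (cat.), CH2Cl2, rt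
Reagents that add atoms: 2,2-dimethoxypropane, COC(C)(C)OC
Why: Acid-catalysed transketalisation of a cis-1,2-diol; no stereocentre is touched.

Step 3
Reactants: 3 meso acetonide
Product: 4 (1R,3R,4S,6S)-3,4-(isopropylidenedioxy)-7-oxabicyclo[4.1.0]heptane (meso epoxide, oxirane anti to the dioxolane)
Conditions: mCPBA, CH2Cl2, 0 °C → rt; chromatographic removal of the syn epoxide
Reagents that add atoms: mCPBA, OOC(=O)c1cccc(Cl)c1
Why: Prilezhaev epoxidation, expected mainly on the face away from the dioxolane. The syn isomer must be removed because the same base would desymmetrise it toward the antipodal enone.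

Step 4
Reactants: 4 meso anti-epoxide
Product: 5 (1S,4R,5S)-4,5-(isopropylidenedioxy)cyclohex-2-en-1-ol
Conditions: (S)-2-(pyrrolidin-1-ylmethyl)pyrrolidine, n-BuLi, THF, 0 °C → rt
Reagents that add atoms: none
Why: Chiral lithium amide rearrangement of a meso epoxide to an allylic alcohol by syn β-elimination. The base removes the proton cis to the oxirane at one of the two enantiotopic CH2 groups, which fixes the acetonide carbons as (4R,5S). Enantiomeric purity is to be checked here and upgraded if needed.

Step 5
Reactants: 5 allylic alcohol
Product: 6 (4R,5S)-4,5-(isopropylidenedioxy)cyclohex-2-en-1-one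
Conditions: MnO2, CH2Cl2, rt
Reagents that add atoms: none
Why: Neutral allylic oxidation, which avoids base-induced β-elimination of the acetonide oxygen. The carbinol centre is deleted and C4/C5 remain.

Step 6
Reactants: 6 enone
Product: 7 tert-butyl{[(3aS,7aR)-2,2-dimethyl-3a,7a-dihydro-1,3-benzodioxol-5-yl]oxy}dimethylsilane (2-silyloxy-1,3-diene)
Conditions: TBSOTf, Et3N, CH2Cl2, −78 → 0 °C; used at once
Reagents that add atoms: tert-butyldimethylsilyl trifluoromethanesulfonate, CC(C)(C)[Si](C)(C)OS(=O)(=O)C(F)(F)F
Why: Soft enolisation at the only enolisable α'-CH2 gives the cross-conjugated silyl dienol ether. The silyl triflate traps the enol before a free enolate can expel the β-acetonide oxygen.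

Step 7
Reactants: 7 2-silyloxy-1,3-diene
Product: 8 endoperoxide: tert-butyldimethylsilyl enol ether (C8a=C4a) of the 2,3-dioxabicyclo[2.2.2]oct-5-ene whose O–O bridge spans C5 and C8 on the face opposite the C6/C7 acetonide (5S,6S,7R,8S)
Conditions: O2, tetraphenylporphyrin (cat.), visible light, CH2Cl2, −78 °C; solution kept cold and carried on
Reagents that add atoms: dioxygen, O=O
Why: Tetraphenylporphyrin sensitises O2 to singlet oxygen, which adds suprafacially to the termini C5 and C8 of the ring-locked s-cis 2-silyloxy-1,3-diene in a [4+2] cycloaddition. The closest known reactions are singlet-oxygen cycloadditions to cis-dihydrocatechol acetonides and to 2-silyloxycyclohexa-1,3-dienes. The one new ring, the 1,2-dioxane of the bicycle, is closed by this cycloaddition with both C–O bonds formed on the same face. C5 and C8 are set together by the C6/C7 dioxolane, which blocks the syn face, so O5 and O8 end up cis to each other and trans to O6/O7. The step needs π-facial selectivity and preference for cycloaddition over the ene and silyl-transfer modes of an enol silane; the fixed s-cis geometry and electron-rich diene favour the [4+2] path, and −78 °C suppresses the others. The C8a enol silane is not consumed, and the product is kept cold because warming lets it push out the allylic C5 peroxide oxygen. The absolute configuration is carried over unchanged from C6 and C7 of 7.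

Step 8
Reactants: 8 endoperoxide
Product: 10 (2S,3R,4R,5S)-2-(tert-butyldimethylsilyloxy)-5-hydroxy-3,4-(isopropylidenedioxy)cyclohexan-1-one (C8a ketone with 8-OTBS and free 5-OH), via cis-5,8-diol enol silane 9 (not isolated)
Conditions: thiourea, MeOH/CH2Cl2, −78 → 0 °C; then DBU (cat.), CH2Cl2, −40 °C; not chromatographed
Reagents that add atoms: none
Why: Thiourea cleaves the O–O bond reductively without touching either C–O bond, giving cis-diol 9. A 1,4 O-to-O silyl migration through a five-membered siliconate then moves the silicon from the enol oxygen to O8, driven by formation of the C8a carbonyl. O5 is transoid across C4a=C8a and cannot reach silicon, so only O8 is capped.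

Step 9
Reactants: 10 8-O-silyl 5-hydroxy ketone
Product: 11 bis(trimethylsilyl) derivative: 5-O-trimethylsilyl ether and C8a=C4a trimethylsilyl enol ether, 8-OTBS and 6,7-acetonide retained
Conditions: TMSOTf (2.5 equiv), Et3N, CH2Cl2, −78 → 0 °C; used crude
Reagents that add atoms: trimethylsilyl trifluoromethanesulfonate, C[Si](C)(C)OS(=O)(=O)C(F)(F)F
Why: O5 is silylated first, then the ketone is soft-enolised. As with other α-silyloxy ketones under triflate/amine conditions, enolisation goes to the non-oxygenated side (the C4a methylene), not the hindered tertiary C8–H. No free β-alkoxide is formed, so retro-aldol and elimination are avoided.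

Step 10
Reactants: 12 2,2,6-trimethyl-4H-1,3-dioxin-4-one; 13 benzyl bromide
Product: 14 2,2-dimethyl-6-(2-phenylethyl)-4H-1,3-dioxin-4-one
Conditions: LDA, THF/DMPU, −78 °C; then 13, −78 → −20 °C
Reagents that add atoms: none
Why: Vinylogous enolate alkylation; the lithium dienolate of the dioxinone reacts with the reactive benzylic halide at the γ-carbon.

Step 11
Reactants: 11 bis(trimethylsilyl) enol silane; 14 phenylethyl dioxinone
Product: 17 (5S,6R,7R,8S)-8-(tert-butyldimethylsilyloxy)-5-hydroxy-6,7-(isopropylidenedioxy)-2-(2-phenylethyl)-5,6,7,8-tetrahydro-4H-chromen-4-one, via (3-phenylpropanoyl)ketene 15 (not isolated), via silyloxydihydropyranone cycloadduct 16 (not isolated)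
Conditions: toluene, 110 °C, 14 in excess added slowly; then CF3CO2H, wet CH2Cl2, 0 °C
Reagents that add atoms: none
Why: Retro-[4+2] of the dioxinone releases acetone and acylketene 15. Hetero-Diels–Alder addition to the enol silane joins C4a to the ketene carbon and the acyl oxygen to C8a; a C-acylation pathway would converge on the same product. Acid then expels Me3SiOH through the C8a oxocarbenium ion to give the pyranone and frees O5 from its trimethylsilyl ether, while the C4a/C8a centres of 16 are erased and C5–C8 are untouched.

Step 12
Reactants: 18 1-(5-bromo-2,4-dihydroxyphenyl)ethanone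
Product: 19 1-[5-bromo-2-hydroxy-4-(methoxymethoxy)phenyl]ethanone
Conditions: MOMCl, K2CO3, acetone, 0 °C → rt
Reagents that add atoms: chloromethyl methyl ether, COCCl
Why: Williamson-type O-alkylation; the 2-OH is chelated to the acetyl carbonyl, so the 4-OH reacts selectively.

Step 13
Reactants: 19 mono-MOM acetophenone; 20 ethyl 3-phenylpropanoate
Product: 22 6-bromo-7-hydroxy-2-(2-phenylethyl)-4H-chromen-4-one, via 1,3-diketone 21 (not isolated)
Conditions: NaH, THF, reflux; then conc. HCl, MeOH, reflux
Reagents that add atoms: none
Why: Crossed Claisen condensation of the methyl ketone enolate with the ester gives the β-diketone. Acid closes and dehydrates it to the chromone and cleaves the MOM ether in the same operation.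

Step 14
Reactants: 22 6-bromo-7-hydroxychromone
Product: 23 6-bromo-7-(methoxymethoxy)-2-(2-phenylethyl)-4H-chromen-4-one
Conditions: MOMCl, iPr2NEt, CH2Cl2, 0 °C → rt
Reagents that add atoms: chloromethyl methyl ether, COCCl
Why: Phenol O-alkylation; the MOM group is small beside the bromide, stable to the basic coupling and cleaved by the acid that opens the acetonide.

Step 15
Reactants: 17 ring-B alcohol; 23 aryl bromide
Product: 24 (5S,6R,7R,8S)-8-(tert-butyldimethylsilyloxy)-6,7-(isopropylidenedioxy)-5-{[7-(methoxymethoxy)-4-oxo-2-(2-phenylethyl)-4H-chromen-6-yl]oxy}-2-(2-phenylethyl)-5,6,7,8-tetrahydro-4H-chromen-4-one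
Conditions: NiBr2(dme) (cat.), 4,4'-di-tert-butyl-2,2'-bipyridine, Ir[dF(CF3)ppy]2(dtbbpy)PF6 (cat.), quinuclidine (cat.), K2CO3, MeCN, blue LEDs, rt; 23 in excess
Reagents that add atoms: none
Why: Nickel/photoredox C(sp2)–O cross-coupling: zerovalent nickel inserts into C6'–Br, the alkoxide of 17 binds, and photo-oxidation to trivalent nickel triggers C–O reductive elimination. The C5–O bond is never broken, so 5S is retained, and O5 is the only free hydroxyl.

Step 16
Reactants: 24 protected ether
Product: 25 (5S,6R,7S,8S)-8-hydroxy-6,7-(isopropylidenedioxy)-5-{[7-(methoxymethoxy)-4-oxo-2-(2-phenylethyl)-4H-chromen-6-yl]oxy}-2-(2-phenylethyl)-5,6,7,8-tetrahydro-4H-chromen-4-one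
Conditions: TBAF, AcOH, THF, 0 °C → rt
Reagents that add atoms: none
Why: Fluoride-induced desilylation; acetic acid buffering protects the pyranones and prevents base-triggered elimination.

Step 17
Reactants: 25 acetonide MOM ether
Product: 26 (5S,6S,7R,8S)-6,7,8-trihydroxy-5-{[7-hydroxy-4-oxo-2-(2-phenylethyl)-4H-chromen-6-yl]oxy}-2-(2-phenylethyl)-5,6,7,8-tetrahydro-4H-chromen-4-one (CNP0248258.1)
Conditions: HCl (2 M aq.), THF, rt
Reagents that add atoms: none
Why: Acid hydrolysis of the isopropylidene ketal and the MOM acetal, both through oxocarbenium ions at the protecting-group carbons. Dilute aqueous acid is chosen because stronger, more ionising media could cleave the allylic C5–OAr bond. No stereocentre is touched.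

## Compound list

1 | cyclohexa-1,4-diene | C1=CCC=CC1 | starting material
2 | cis-cyclohex-4-ene-1,2-diol (meso) | O[C@@H]1CC=CC[C@@H]1O | intermediate
3 | (3aR,7aS)-2,2-dimethyl-3a,4,7,7a-tetrahydro-1,3-benzodioxole | CC1(C)O[C@@H]2CC=CC[C@@H]2O1 | intermediate
4 | (1R,3R,4S,6S)-3,4-(isopropylidenedioxy)-7-oxabicyclo[4.1.0]heptane (meso, oxirane anti to dioxolane) | C1[C@@H]2O[C@@H]2C[C@H]3OC(C)(C)O[C@H]31 | intermediate
5 | (1S,4R,5S)-4,5-(isopropylidenedioxy)cyclohex-2-en-1-ol | O[C@H]1C[C@@H]2OC(C)(C)O[C@@H]2C=C1 | intermediate
6 | (4R,5S)-4,5-(isopropylidenedioxy)cyclohex-2-en-1-one | O=C1C[C@@H]2OC(C)(C)O[C@@H]2C=C1 | intermediate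
7 | tert-butyl{[(3aS,7aR)-2,2-dimethyl-3a,7a-dihydro-1,3-benzodioxol-5-yl]oxy}dimethylsilane | CC(C)(C)[Si](C)(C)OC1=C[C@@H]2OC(C)(C)O[C@@H]2C=C1 | intermediate
8 | endoperoxide bridging C5 and C8 anti to the acetonide, C8a TBS enol ether | CC(C)(C)[Si](C)(C)OC1=C[C@@H]2OO[C@H]1[C@@H]3OC(C)(C)O[C@@H]32 | intermediate
9 | cis-5,8-diol with C8a=C4a TBS enol ether and 6,7-acetonide (not isolated) | CC(C)(C)[Si](C)(C)OC1=C[C@H](O)[C@H]2OC(C)(C)O[C@H]2[C@@H]1O | intermediate
10 | (2S,3R,4R,5S)-2-(tert-butyldimethylsilyloxy)-5-hydroxy-3,4-(isopropylidenedioxy)cyclohexan-1-one | O=C1C[C@H](O)[C@H]2OC(C)(C)O[C@H]2[C@@H]1O[Si](C)(C)C(C)(C)C | intermediate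
11 | 5-O-TMS ether, C8a=C4a TMS enol ether, 8-OTBS, 6,7-acetonide | C[Si](C)(C)OC1=C[C@H](O[Si](C)(C)C)[C@H]2OC(C)(C)O[C@H]2[C@@H]1O[Si](C)(C)C(C)(C)C | intermediate
12 | 2,2,6-trimethyl-4H-1,3-dioxin-4-one | CC1=CC(=O)OC(C)(C)O1 | starting material
13 | benzyl bromide | BrCc1ccccc1 | starting material
14 | 2,2-dimethyl-6-(2-phenylethyl)-4H-1,3-dioxin-4-one | O=C1C=C(CCc2ccccc2)OC(C)(C)O1 | intermediate
15 | (3-phenylpropanoyl)ketene (not isolated) | O=C=CC(=O)CCc1ccccc1 | intermediate
16 | 8a-(trimethylsilyloxy)-4a,8a-dihydro cycloadduct, ring fusion drawn as expected from addition anti to the silyloxy groups and erased in the same step (not isolated) | O=C1C=C(CCc2ccccc2)O[C@@]2(O[Si](C)(C)C)[C@@H]1[C@H](O[Si](C)(C)C)[C@H]3OC(C)(C)O[C@H]3[C@@H]2O[Si](C)(C)C(C)(C)C | intermediate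
17 | (5S,6R,7R,8S)-8-(tert-butyldimethylsilyloxy)-5-hydroxy-6,7-(isopropylidenedioxy)-2-(2-phenylethyl)-5,6,7,8-tetrahydro-4H-chromen-4-one | O=c1cc(CCc2ccccc2)oc2c1[C@H](O)[C@H]3OC(C)(C)O[C@H]3[C@@H]2O[Si](C)(C)C(C)(C)C | intermediate
18 | 1-(5-bromo-2,4-dihydroxyphenyl)ethanone | CC(=O)c1cc(Br)c(O)cc1O | starting material
19 | 1-[5-bromo-2-hydroxy-4-(methoxymethoxy)phenyl]ethanone | CC(=O)c1cc(Br)c(OCOC)cc1O | intermediate
20 | ethyl 3-phenylpropanoate | CCOC(=O)CCc1ccccc1 | starting material
21 | 1-[5-bromo-2-hydroxy-4-(methoxymethoxy)phenyl]-5-phenylpentane-1,3-dione (not isolated) | O=C(CC(=O)CCc1ccccc1)c1cc(Br)c(OCOC)cc1O | intermediate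
22 | 6-bromo-7-hydroxy-2-(2-phenylethyl)-4H-chromen-4-one | O=c1cc(CCc2ccccc2)oc2cc(O)c(Br)cc12 | intermediate
23 | 6-bromo-7-(methoxymethoxy)-2-(2-phenylethyl)-4H-chromen-4-one | COCOc1cc2oc(CCc3ccccc3)cc(=O)c2cc1Br | intermediate
24 | (5S,6R,7R,8S) coupled ether with 8-OTBS, 6,7-acetonide and 7'-OMOM | O=c1cc(CCc2ccccc2)oc2c1[C@H](Oc1cc3c(=O)cc(CCc4ccccc4)oc3cc1OCOC)[C@H]3OC(C)(C)O[C@H]3[C@@H]2O[Si](C)(C)C(C)(C)C | intermediate
25 | (5S,6R,7S,8S) coupled ether with free 8-OH, 6,7-acetonide and 7'-OMOM | O=c1cc(CCc2ccccc2)oc2c1[C@H](Oc1cc3c(=O)cc(CCc4ccccc4)oc3cc1OCOC)[C@H]3OC(C)(C)O[C@H]3[C@@H]2O | intermediate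
26 | (5S,6S,7R,8S)-6,7,8-trihydroxy-5-{[7-hydroxy-4-oxo-2-(2-phenylethyl)-4H-chromen-6-yl]oxy}-2-(2-phenylethyl)-5,6,7,8-tetrahydro-4H-chromen-4-one | O=c1cc(CCc2ccccc2)oc2c1[C@H](Oc1cc3c(=O)cc(CCc4ccccc4)oc3cc1O)[C@@H](O)[C@@H](O)[C@@H]2O | target

## Step count and risks

Total step count: 17. Longest linear sequence: 13 steps (steps 1–9, 11, 15, 16, 17).

**Step 7 (key step).** The likely failures are incomplete facial discrimination, diversion of singlet oxygen into ene or silyl-transfer modes at the enol silane, and fragmentation of the electron-rich allylic peroxide (the enol silane ejecting the C5 oxygen) before it is reduced. Fallback, from 7 to 10: Rubottom oxidation of the enol-silane double bond (dimethyldioxirane, acetone, −78 °C) anti to the dioxolane gives the 8-silyloxy enone F1. Weitz–Scheffer epoxidation (t-BuOOH, DBU, CH2Cl2) on the face anti to the dioxolane gives the 4a,5-epoxy ketone F2. Reductive opening at C4a (PhSeSePh, NaBH4, AcOH, EtOH) gives 10. This replaces one cycloaddition by two separate facial selections under the same acetonide bias.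

**Step 8.** The silyl transfer may lag behind dehydration. Once the ketone is unveiled the C5 hydroxyl is β to it, and the base that triggers the shift can also start its E1cB loss. Fallback, from 9 to 17, without the shift: both hydroxyls are capped with N,O-bis(trimethylsilyl)acetamide to give the bis(trimethylsilyl) ether F3, keeping the original C8a enol silane. Annulation with 14 and the acid work-up of step 11 gives the 5,8-diol F4. O8 is then silylated selectively (TBSCl, imidazole, DMF), the C5 hydroxyl being held in a hydrogen bond to the C4 carbonyl, to give 17.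

**Step 11.** Dimerisation and decay of the acylketene may outpace its addition to a hindered trisubstituted enol silane flanked by two silyloxy groups, and C5 may partly ionise during the acid-induced loss of silanol. Fallback, from 11 to 17: 5-phenylpent-2-ynal F5 is made by formylation of 4-phenylbut-1-yne. MeLi converts 11 into the lithium enolate F6, whose aldol addition to F5 gives the propargylic aldol F7. Dess–Martin oxidation gives the alkynyl 1,3-diketone F8. Amine-catalysed 6-endo oxa-Michael closure, then the acid work-up of step 11, gives 17.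

**Step 15.** C–O reductive elimination from nickel may be slow for a hindered secondary alkoxide and an electron-rich, ortho-substituted aryl group, so protodebromination of 23 and hydrogen abstraction at the activated C5–H could take over. Fallback, from 17 to 24, with the phenol as nucleophile and double inversion at C5: Mitsunobu reaction of 17 with 4-nitrobenzoic acid (PPh3, DIAD) gives the 5-epi 4-nitrobenzoate F9. K2CO3/MeOH frees the 5-epi alcohol F10. Bromide 23 is converted by Miyaura borylation (B2pin2, Pd(dppf)Cl2, KOAc) into the pinacol boronate F11 and oxidised (NaBO3·4H2O) to the 6-hydroxychromone F12. A second Mitsunobu reaction of F10 with F12 inverts C5 again and gives 24.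

## Further compounds

F1 | step 7 | 6-(tert-butyldimethylsilyloxy)-4,5-(isopropylidenedioxy)cyclohex-2-en-1-one, silyloxy group (O8) trans to the acetonide | O=C1C=C[C@H]2OC(C)(C)O[C@H]2[C@@H]1O[Si](C)(C)C(C)(C)C
F2 | step 7 | 4a,5-epoxy ketone, oxirane anti to the acetonide, 8-OTBS | O=C1[C@@H]2O[C@@H]2[C@H]3OC(C)(C)O[C@H]3[C@@H]1O[Si](C)(C)C(C)(C)C
F3 | step 8 | 5,8-bis(trimethylsilyl) ether of diol 9 with C8a TBS enol ether | CC(C)(C)[Si](C)(C)OC1=C[C@H](O[Si](C)(C)C)[C@H]2OC(C)(C)O[C@H]2[C@@H]1O[Si](C)(C)C
F4 | step 8 | 5,8-dihydroxy-6,7-(isopropylidenedioxy)-2-(2-phenylethyl)-5,6,7,8-tetrahydro-4H-chromen-4-one | O=c1cc(CCc2ccccc2)oc2c1[C@H](O)[C@H]3OC(C)(C)O[C@H]3[C@@H]2O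
F5 | step 11 | 5-phenylpent-2-ynal | O=CC#CCCc1ccccc1
F6 | step 11 | lithium enolate (C8a=C4a) of the 5-O-TMS 8-O-TBS ketone | [Li+].[O-]C1=C[C@H](O[Si](C)(C)C)[C@H]2OC(C)(C)O[C@H]2[C@@H]1O[Si](C)(C)C(C)(C)C
F7 | step 11 | propargylic aldol at C4a (mixture at C4a and the carbinol carbon) | O=C1C(C(O)C#CCCc2ccccc2)[C@H](O[Si](C)(C)C)[C@H]3OC(C)(C)O[C@H]3[C@@H]1O[Si](C)(C)C(C)(C)C
F8 | step 11 | alkynyl 1,3-diketone (C4a acylated by 5-phenylpent-2-ynoyl) | O=C1C(C(=O)C#CCCc2ccccc2)[C@H](O[Si](C)(C)C)[C@H]3OC(C)(C)O[C@H]3[C@@H]1O[Si](C)(C)C(C)(C)C
F9 | step 15 | 5-epi 4-nitrobenzoate of 17 | O=c1cc(CCc2ccccc2)oc2c1[C@@H](OC(=O)c4ccc(cc4)[N+](=O)[O-])[C@H]3OC(C)(C)O[C@H]3[C@@H]2O[Si](C)(C)C(C)(C)C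
F10 | step 15 | 5-epi alcohol of 17 | O=c1cc(CCc2ccccc2)oc2c1[C@@H](O)[C@H]3OC(C)(C)O[C@H]3[C@@H]2O[Si](C)(C)C(C)(C)C
F11 | step 15 | 7-(methoxymethoxy)-2-(2-phenylethyl)-6-(4,4,5,5-tetramethyl-1,3,2-dioxaborolan-2-yl)-4H-chromen-4-one | COCOc1cc2oc(CCc3ccccc3)cc(=O)c2cc1B1OC(C)(C)C(C)(C)O1
F12 | step 15 | 6-hydroxy-7-(methoxymethoxy)-2-(2-phenylethyl)-4H-chromen-4-one | COCOc1cc2oc(CCc3ccccc3)cc(=O)c2cc1O
A1 | alternative 1 | 7-(benzyloxy)-4-oxo-2-(2-phenylethyl)-4H-chromen-6-yl 2,3,4-tri-O-benzyl-6-deoxy-α-D-lyxo-hex-5-enopyranoside | C=C1O[C@H](Oc2cc3c(=O)cc(CCc4ccccc4)oc3cc2OCc2ccccc2)[C@@H](OCc2ccccc2)[C@@H](OCc2ccccc2)[C@@H]1OCc1ccccc1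
A2 | alternative 1 | ring-B cyclohexanone (C8a carbonyl, C4a methylene) with the C5 aryl ether and 6,7,8-tri-O-benzyl groups | O=C1C[C@H](Oc2cc3c(=O)cc(CCc4ccccc4)oc3cc2OCc2ccccc2)[C@@H](OCc2ccccc2)[C@@H](OCc2ccccc2)[C@@H]1OCc1ccccc1
A3 | alternative 2 | 2-methoxy-3-(methoxymethoxy)-4,5-(isopropylidenedioxy)-6-[(4-methoxybenzyl)oxy]octa-1,7-diene | C=C[C@H](OCc1ccc(OC)cc1)[C@H]1OC(C)(C)O[C@H]1[C@H](OCOC)C(OC)=C
A4 | alternative 2 | ring-B methyl enol ether with 5-OPMB, 6,7-acetonide and 8-OMOM | COC1=C[C@H](OCc2ccc(OC)cc2)[C@H]2OC(C)(C)O[C@H]2[C@@H]1OCOC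
A5 | alternative 3 | C8a=C4a trimethylsilyl enol ether with 5-OTBS, 6,7-acetonide and 8-OMOM | C[Si](C)(C)OC1=C[C@H](O[Si](C)(C)C(C)(C)C)[C@H]2OC(C)(C)O[C@H]2[C@@H]1OCOC
A6 | alternative 3 | 5-OTBS 6,7-acetonide 8-OMOM 2-(2-phenylethyl)-5,6,7,8-tetrahydrochromone | O=c1cc(CCc2ccccc2)oc2c1[C@H](O[Si](C)(C)C(C)(C)C)[C@H]3OC(C)(C)O[C@H]3[C@@H]2OCOC
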